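**Retrosynthetic overview**

1. Numbering (cembrane type): C1 bears the acrylic acid (C15–C17); the carbocycle is C1–C14, with C3 (OH), C4 (CH3, ether O), C7 (ether CH), C8 (=CH2), C11 (OAc), C12 (CH3, OH).
2. Last ring: the fourteen-membered carbocycle is closed by the C13–C14 bond. A C14 α-sulfonyl carbanion opens, at C13, the 2,2-disubstituted oxirane C12/C13 that forms in the flask by Payne rearrangement of a Sharpless epoxy alcohol (C13–OH, C11/C12 oxirane).
3. Enabling feature: C13 is the CH2 arm of the secondary/tertiary 1,2-diol C11(O)–C12(CH3)(OH). Oxirane migration of an (E)-2-methylallylic alcohol epoxide exposes exactly this carbon and delivers both carbinol centres, and the oxolane ring (C4–O–C7), already in place, pre-folds the chain.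
4. First ring: the oxolane, by Shi epoxidation of the (Z)-C3=C4 alkene, CBS reduction at C7 and 5-exo opening at C4; C5–C6 comes from alkylation of a methyl ketone enolate with an allylic bromide.
5. Fragments: C14–C1–C5 with the C1 stereocentre and the (Z)-alkene come from α'-hydroxylation and C–C cleavage of the (S)-carvone ring; C6–C13 comes from 1-methylcyclopentene.

Key step: step 17

Remark on the chemistry: the locants above are used throughout; centres that are destroyed later (ring C6 in 4, C14 in 23) are carried as epimer mixtures, and the methyl ketone enolate of step 11 is assumed to be too weak a base to deprotonate the sulfone in THF.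

**Route**

Step 1
Reactants: 1 (S)-carvone
Product: 2 (5S)-5-(3-hydroxyprop-1-en-2-yl)-2-methylcyclohex-2-en-1-one
Conditions: SeO2 (cat.), t-BuOOH, CH2Cl2, rt
Reagents that add atoms: tert-butyl hydroperoxide, CC(C)(C)OO
Why: Selenium dioxide allylic oxidation (ene reaction then [2,3]-shift) should attack the methyl group of the electron-rich 1,1-disubstituted alkene in preference to its methine and to the electron-poor enone, so the ring stereocentre is untouched.

Step 2
Reactants: 2 (5S)-5-(3-hydroxyprop-1-en-2-yl)-2-methylcyclohex-2-en-1-one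
Product: 3 (5S)-5-{3-[(tert-butyldiphenylsilyl)oxy]prop-1-en-2-yl}-2-methylcyclohex-2-en-1-one
Conditions: t-BuPh2SiCl, imidazole, CH2Cl2, 0 °C to rt
Reagents that add atoms: tert-butyl(chloro)diphenylsilane, CC(C)(C)[Si](Cl)(c1ccccc1)c1ccccc1
Why: Standard silylation of the primary allylic alcohol gives an ether that should survive the bases, hydrides and mild acid used up to step 19.

Step 3
Reactants: 3 (5S)-5-{3-[(tert-butyldiphenylsilyl)oxy]prop-1-en-2-yl}-2-methylcyclohex-2-en-1-one
Product: 4 (6RS)-5-{3-[(tert-butyldiphenylsilyl)oxy]prop-1-en-2-yl}-6-hydroxy-2-methylcyclohex-2-en-1-one (C5 as in 3)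
Conditions: LiN(iPr)2, THF, −78 °C; then 2-(benzenesulfonyl)-3-phenyloxaziridine, −78 °C; aqueous work-up
Reagents that add atoms: 2-(benzenesulfonyl)-3-phenyloxaziridine, O=S(=O)(c1ccccc1)N1OC1c1ccccc1
Why: Kinetic deprotonation gives the cross-conjugated α' enolate, which the oxaziridine hydroxylates (Davis oxidation); the new carbinol centre is removed in step 4, so its configuration is irrelevant.

Step 4
Reactants: 4 (6RS)-5-{3-[(tert-butyldiphenylsilyl)oxy]prop-1-en-2-yl}-6-hydroxy-2-methylcyclohex-2-en-1-one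
Product: 6 methyl (2Z,5R)-6-{[(tert-butyldiphenylsilyl)oxy]methyl}-5-(hydroxymethyl)-2-methylhepta-2,6-dienoate, via aldehyde ester 5 (not isolated)
Conditions: Pb(OAc)4, MeOH–benzene, 0 °C; filtration; then NaBH4, MeOH, −20 °C
Reagents that add atoms: methanol, CO
Why: Glycol-type cleavage of the α-hydroxy ketone by tetravalent lead in methanol breaks the bond between the carbonyl carbon and the carbinol carbon, giving the methyl ester with the ring-imposed (Z)-alkene and the C14 aldehyde, which is reduced at once by borohydride so that the adjacent stereocentre C1 cannot epimerise and the alkene cannot move into conjugation.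

Step 5
Reactants: 6 methyl (2Z,5R)-6-{[(tert-butyldiphenylsilyl)oxy]methyl}-5-(hydroxymethyl)-2-methylhepta-2,6-dienoate
Product: 8 methyl (2Z,5R)-6-{[(tert-butyldiphenylsilyl)oxy]methyl}-2-methyl-5-[(phenylsulfonyl)methyl]hepta-2,6-dienoate, via iodide 7 (not isolated)
Conditions: PPh3, I2, imidazole, CH2Cl2, 0 °C; then PhSO2Na, DMF, 40 °C
Reagents that add atoms: sodium benzenesulfinate, [Na+].[O-]S(=O)c1ccccc1
Why: Appel-type iodination followed by SN2 S-alkylation of the sulfinate installs the carbanion-stabilising group at C14 without touching the neighbouring stereocentre.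

Step 6
Reactants: 8 methyl (2Z,5R)-6-{[(tert-butyldiphenylsilyl)oxy]methyl}-2-methyl-5-[(phenylsulfonyl)methyl]hepta-2,6-dienoate
Product: 9 (2Z,5R)-6-{[(tert-butyldiphenylsilyl)oxy]methyl}-2-methyl-5-[(phenylsulfonyl)methyl]hepta-2,6-dien-1-ol
Conditions: i-Bu2AlH, CH2Cl2, −78 °C; aq. KNaC4H4O6 work-up
Reagents that add atoms: none
Why: 1,2-Reduction of the enoate by the aluminium hydride at low temperature gives the allylic alcohol with the (Z)-geometry intact, the sulfone and silyl ether being inert.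

Step 7
Reactants: 9 (2Z,5R)-6-{[(tert-butyldiphenylsilyl)oxy]methyl}-2-methyl-5-[(phenylsulfonyl)methyl]hepta-2,6-dien-1-ol
Product: 10 (2Z,5R)-1-bromo-6-{[(tert-butyldiphenylsilyl)oxy]methyl}-2-methyl-5-[(phenylsulfonyl)methyl]hepta-2,6-diene
Conditions: CBr4, PPh3, CH2Cl2, −20 °C
Reagents that add atoms: tetrabromomethane, BrC(Br)(Br)Br
Why: Appel bromination proceeds by SN2 displacement at the primary allylic carbon under neutral conditions, so the (Z)-alkene and the base-sensitive sulfone are preserved.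

Step 8
Reactants: 11 1-methylcyclopentene
Product: 12 5-oxohexanal
Conditions: O3, CH2Cl2, −78 °C; then Me2S, −78 °C to rt
Reagents that add atoms: ozone, [O-][O+]=O
Why: Ozonolysis with reductive work-up cleaves the only alkene to the keto aldehyde.

Step 9
Reactants: 12 5-oxohexanal
Product: 13 ethyl (2E)-2-methyl-7-oxooct-2-enoate
Conditions: Ph3P=C(CH3)CO2Et, CH2Cl2, rt
Reagents that add atoms: ethyl 2-(triphenylphosphoranylidene)propanoate, CCOC(=O)C(C)=P(c1ccccc1)(c1ccccc1)c1ccccc1
Why: The stabilised ylide reacts only with the aldehyde (Wittig reaction) and should give the (E)-trisubstituted enoate, as is general for stabilised ylides.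

Step 10
Reactants: 13 ethyl (2E)-2-methyl-7-oxooct-2-enoate
Product: 14 ethyl (2E)-2-methyl-6-methylidene-7-oxooct-2-enoate
Conditions: paraformaldehyde, N-methylanilinium trifluoroacetate, THF, reflux
Reagents that add atoms: formaldehyde (as paraformaldehyde), C=O
Why: Mannich-type α-methylenation (aminomethylation then elimination) proceeds through the more substituted enol and so places the methylidene group on C8, leaving the methyl group C6 as the only enolisable position.

Step 11
Reactants: 14 ethyl (2E)-2-methyl-6-methylidene-7-oxooct-2-enoate; 10 (2Z,5R)-1-bromo-6-{[(tert-butyldiphenylsilyl)oxy]methyl}-2-methyl-5-[(phenylsulfonyl)methyl]hepta-2,6-diene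
Product: 15 ethyl (2E,10Z,13R)-14-{[(tert-butyldiphenylsilyl)oxy]methyl}-2,10-dimethyl-6-methylidene-7-oxo-13-[(phenylsulfonyl)methyl]pentadeca-2,10,14-trienoate
Conditions: 14, LiN(iPr)2 (1.0 equiv), THF, −78 °C; then 10, DMPU, −78 to −40 °C
Reagents that add atoms: none
Why: Kinetic deprotonation can occur only at the methyl group (C6), and the lithium enolate, too weak a base to deprotonate the sulfone, is alkylated by the allylic bromide in an SN2 reaction that forms C5–C6 and keeps the (Z)-alkene.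

Step 12
Reactants: 15 ethyl (2E,10Z,13R)-14-{[(tert-butyldiphenylsilyl)oxy]methyl}-2,10-dimethyl-6-methylidene-7-oxo-13-[(phenylsulfonyl)methyl]pentadeca-2,10,14-trienoate
Product: 16 ethyl (2E,10S,11R,13R)-14-{[(tert-butyldiphenylsilyl)oxy]methyl}-10,11-epoxy-2,10-dimethyl-6-methylidene-7-oxo-13-[(phenylsulfonyl)methyl]pentadeca-2,14-dienoate
Conditions: D-fructose-derived Shi ketone (30 mol%), Oxone (KHSO5), K2CO3, Bu4NHSO4, MeCN–CH2(OMe)2–aqueous buffer (pH 10.5), 0 °C
Reagents that add atoms: potassium peroxymonosulfate, [K+].[O-]S(=O)(=O)OO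
Why: Shi epoxidation: the chiral dioxirane should epoxidise only the electron-rich trisubstituted C3=C4 alkene (the enone, the enoate and the silyloxy-substituted 1,1-disubstituted alkene are deactivated), and the spiro transition-state model for this ketone predicts the (3R,4S)-oxirane, the catalyst overriding the remote C1 centre.

Step 13
Reactants: 16 ethyl (2E,10S,11R,13R)-14-{[(tert-butyldiphenylsilyl)oxy]methyl}-10,11-epoxy-2,10-dimethyl-6-methylidene-7-oxo-13-[(phenylsulfonyl)methyl]pentadeca-2,14-dienoate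
Product: 18 ethyl (2E)-6-[(2S,5R)-5-{(1R,3R)-4-{[(tert-butyldiphenylsilyl)oxy]methyl}-1-hydroxy-3-[(phenylsulfonyl)methyl]pent-4-en-1-yl}-5-methyloxolan-2-yl]-2-methylhepta-2,6-dienoate, via hydroxy oxirane 17 (not isolated)
Conditions: (R)-2-methyl-CBS-oxazaborolidine (20 mol%), catecholborane, toluene, −78 °C; MeOH; then camphorsulfonic acid (cat.), CH2Cl2, 0 °C
Reagents that add atoms: none
Why: Corey–Bakshi–Shibata reduction with the alkenyl group as the large substituent should set C7 as S, and acid then triggers 5-exo-tet attack of this hydroxyl on the tertiary oxirane carbon C4 with inversion, which closes the 2,5-cis-oxolane and leaves the C3 oxygen in place (retention) as the free alcohol.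

Step 14
Reactants: 18 ethyl (2E)-6-[(2S,5R)-5-{(1R,3R)-4-{[(tert-butyldiphenylsilyl)oxy]methyl}-1-hydroxy-3-[(phenylsulfonyl)methyl]pent-4-en-1-yl}-5-methyloxolan-2-yl]-2-methylhepta-2,6-dienoate
Product: 19 ethyl (2E)-6-[(2S,5R)-5-{(1R,3R)-1-[(tert-butyldimethylsilyl)oxy]-4-{[(tert-butyldiphenylsilyl)oxy]methyl}-3-[(phenylsulfonyl)methyl]pent-4-en-1-yl}-5-methyloxolan-2-yl]-2-methylhepta-2,6-dienoate
Conditions: t-BuMe2SiOTf, 2,6-lutidine, CH2Cl2, −78 to 0 °C
Reagents that add atoms: tert-butyldimethylsilyl trifluoromethanesulfonate, CC(C)(C)[Si](C)(C)OS(=O)(=O)C(F)(F)F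
Why: Silyl triflate silylation masks the hindered secondary C3 hydroxyl so that the later acetylation can single out C11.

Step 15
Reactants: 19 ethyl (2E)-6-[(2S,5R)-5-{(1R,3R)-1-[(tert-butyldimethylsilyl)oxy]-4-{[(tert-butyldiphenylsilyl)oxy]methyl}-3-[(phenylsulfonyl)methyl]pent-4-en-1-yl}-5-methyloxolan-2-yl]-2-methylhepta-2,6-dienoate
Product: 20 (2E)-6-[(2S,5R)-5-{(1R,3R)-1-[(tert-butyldimethylsilyl)oxy]-4-{[(tert-butyldiphenylsilyl)oxy]methyl}-3-[(phenylsulfonyl)methyl]pent-4-en-1-yl}-5-methyloxolan-2-yl]-2-methylhepta-2,6-dien-1-ol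
Conditions: i-Bu2AlH, CH2Cl2, −78 °C; aq. KNaC4H4O6 work-up
Reagents that add atoms: none
Why: 1,2-Reduction of the enoate gives the (E)-2-methylallylic alcohol (C13–OH) needed for the directed epoxidation.

Step 16
Reactants: 20 (2E)-6-[(2S,5R)-5-{(1R,3R)-1-[(tert-butyldimethylsilyl)oxy]-4-{[(tert-butyldiphenylsilyl)oxy]methyl}-3-[(phenylsulfonyl)methyl]pent-4-en-1-yl}-5-methyloxolan-2-yl]-2-methylhepta-2,6-dien-1-ol
Product: 21 [(2S,3S)-3-{3-[(2S,5R)-5-{(1R,3R)-1-[(tert-butyldimethylsilyl)oxy]-4-{[(tert-butyldiphenylsilyl)oxy]methyl}-3-[(phenylsulfonyl)methyl]pent-4-en-1-yl}-5-methyloxolan-2-yl]but-3-en-1-yl}-2-methyloxiran-2-yl]methanol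
Conditions: Ti(OiPr)4 (10 mol%), L-(+)-diisopropyl tartrate (12 mol%), t-BuOOH, 4 Å molecular sieves, CH2Cl2, −20 °C
Reagents that add atoms: tert-butyl hydroperoxide, CC(C)(C)OO
Why: Sharpless asymmetric epoxidation acts only on the allylic alcohol alkene, and the L-tartrate ligand should deliver oxygen to the face that gives the (11S,12S)-epoxy alcohol, reagent control overriding the distant stereocentres.

Step 17
Reactants: 21 [(2S,3S)-3-{3-[(2S,5R)-5-{(1R,3R)-1-[(tert-butyldimethylsilyl)oxy]-4-{[(tert-butyldiphenylsilyl)oxy]methyl}-3-[(phenylsulfonyl)methyl]pent-4-en-1-yl}-5-methyloxolan-2-yl]but-3-en-1-yl}-2-methyloxiran-2-yl]methanol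
Product: 23 macrocyclic sulfone diol (14-phenylsulfonyl-3-O-TBS-16-O-TBDPS-4,7-epoxycembra-8(19),15(17)-diene-11,12-diol; C14 epimers), via terminal oxirane 22 (not isolated)
Conditions: KN(SiMe3)2 (3 equiv), 18-crown-6, THF, slow addition of 21 (final 2 mM), 0 to 40 °C; then pH 7 buffer
Reagents that add atoms: none
Why: Proposed new method: the base deprotonates the C13 hydroxyl and, reversibly, C14 next to the sulfone; the alkoxide attacks C12 from the rear of its C–O bond (Payne rearrangement, inversion at C12) and so equilibrates 21 with the 2,2-disubstituted terminal oxirane 22, whose unhindered CH2 (C13) is then opened irreversibly by the C14 carbanion in an SN2 reaction that forms the C13–C14 bond. The closest known reaction types are the Payne rearrangement with capture of the terminal oxirane by carbon nucleophiles (sulfoxonium ylides, cyanide) and the closure of fourteen-membered cembrane rings by intramolecular opening of an epoxide with a sulfur-stabilised carbanion; only their combination in one macrocyclisation is without precedent. One ring is closed, the fourteen-membered carbocycle, in the 14-exo-tet mode at C13, and with the oxolane already present this gives the complete oxa-bridged bicycle. C11 keeps the configuration set by the Sharpless epoxidation because its C–O bond is never broken, C12 is fixed by the single inversion of the oxirane migration (the migrating oxygen ends as the tertiary hydroxyl), and the sulfone-bearing centre C14 is formed without control and is erased in step 18. The step needs attack at C13 of the minor isomer 22 to outrun direct attack on the trisubstituted oxirane of 21 (at C11 or C12, giving twelve- or thirteen-membered rings at hindered carbons) and intermolecular reaction: the primary terminus, the draining of a fast oxirane pre-equilibrium by the irreversible C–C bond formation and high dilution should secure this, and because C3 is silylated and the C3/C4 oxirane has already been consumed in the oxolane, no other electrophile (in particular no 4-exo opening close to C1) is on offer.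

Step 18
Reactants: 23 macrocyclic sulfone diol
Product: 24 macrocyclic diol (3-O-TBS-16-O-TBDPS-4,7-epoxycembra-8(19),15(17)-diene-11,12-diol)
Conditions: Na(Hg) (6% Na), Na2HPO4, MeOH–THF, −20 °C
Reagents that add atoms: none
Why: Electron transfer from sodium amalgam cleaves the C–S bond (reductive desulfonylation) and turns C14 into the required CH2 group without affecting the isolated alkenes, the silyl ethers or the diol.

Step 19
Reactants: 24 macrocyclic diol
Product: 25 macrocyclic 11-acetate (11-O-acetyl derivative of 24)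
Conditions: Ac2O, pyridine, DMAP (cat.), CH2Cl2, 0 °C to rt
Reagents that add atoms: acetic anhydride, CC(=O)OC(C)=O
Why: Acylation with DMAP catalysis should take place at the secondary C11 hydroxyl only, the tertiary C12 hydroxyl being too hindered and C3 being silylated.

Step 20
Reactants: 25 macrocyclic 11-acetate
Product: 26 11-O-acetyl-4,7-epoxycembra-8(19),15(17)-diene-3,11,12,16-tetrol (3,12,16-triol)
Conditions: Bu4NF, AcOH (1:1), THF, rt to 40 °C
Reagents that add atoms: none
Why: Fluoride cleaves both silyl ethers, and buffering with acetic acid keeps the medium too weakly basic for migration or loss of the C11 acetate.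

Step 21
Reactants: 26 11-O-acetyl-4,7-epoxycembra-8(19),15(17)-diene-3,11,12,16-tetrol
Product: 28 target, via enal 27 (not isolated)
Conditions: MnO2, CH2Cl2, rt; filtration; then NaClO2, NaH2PO4, 2-methylbut-2-ene, t-BuOH–H2O, 0 °C to rt
Reagents that add atoms: sodium chlorite, [Na+].[O-]Cl=O
Why: Manganese dioxide oxidises only the primary allylic alcohol (C16) to the enal, and Pinnick oxidation with an alkene scavenger converts it to the acrylic acid without touching the secondary and tertiary alcohols or the methylidene groups.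

**Compound list**

1 | (S)-(+)-carvone, (5S)-2-methyl-5-(prop-1-en-2-yl)cyclohex-2-en-1-one | O=C1C(C)=CC[C@H](C(C)=C)C1 | starting material
2 | (5S)-5-(3-hydroxyprop-1-en-2-yl)-2-methylcyclohex-2-en-1-one | O=C1C(C)=CC[C@H](C(=C)CO)C1 | intermediate
3 | (5S)-5-{3-[(tert-butyldiphenylsilyl)oxy]prop-1-en-2-yl}-2-methylcyclohex-2-en-1-one | O=C1C(C)=CC[C@H](C(=C)CO[Si](c2ccccc2)(c2ccccc2)C(C)(C)C)C1 | intermediate
4 | (6RS)-5-{3-[(tert-butyldiphenylsilyl)oxy]prop-1-en-2-yl}-6-hydroxy-2-methylcyclohex-2-en-1-one, C5 as in 3, both C6 epimers | O=C1C(C)=CC[C@H](C(=C)CO[Si](c2ccccc2)(c2ccccc2)C(C)(C)C)C1O | intermediate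
5 | methyl (2Z,5R)-6-{[(tert-butyldiphenylsilyl)oxy]methyl}-5-formyl-2-methylhepta-2,6-dienoate | O=C[C@@H](C(=C)CO[Si](c1ccccc1)(c1ccccc1)C(C)(C)C)C/C=C(/C)C(=O)OC | intermediate (not isolated)
6 | methyl (2Z,5R)-6-{[(tert-butyldiphenylsilyl)oxy]methyl}-5-(hydroxymethyl)-2-methylhepta-2,6-dienoate | OC[C@@H](C(=C)CO[Si](c1ccccc1)(c1ccccc1)C(C)(C)C)C/C=C(/C)C(=O)OC | intermediate
7 | methyl (2Z,5R)-6-{[(tert-butyldiphenylsilyl)oxy]methyl}-5-(iodomethyl)-2-methylhepta-2,6-dienoate | IC[C@@H](C(=C)CO[Si](c1ccccc1)(c1ccccc1)C(C)(C)C)C/C=C(/C)C(=O)OC | intermediate (not isolated)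
8 | methyl (2Z,5R)-6-{[(tert-butyldiphenylsilyl)oxy]methyl}-2-methyl-5-[(phenylsulfonyl)methyl]hepta-2,6-dienoate | O=S(=O)(c1ccccc1)C[C@@H](C(=C)CO[Si](c2ccccc2)(c2ccccc2)C(C)(C)C)C/C=C(/C)C(=O)OC | intermediate
9 | (2Z,5R)-6-{[(tert-butyldiphenylsilyl)oxy]methyl}-2-methyl-5-[(phenylsulfonyl)methyl]hepta-2,6-dien-1-ol | O=S(=O)(c1ccccc1)C[C@@H](C(=C)CO[Si](c2ccccc2)(c2ccccc2)C(C)(C)C)C/C=C(/C)CO | intermediate
10 | (2Z,5R)-1-bromo-6-{[(tert-butyldiphenylsilyl)oxy]methyl}-2-methyl-5-[(phenylsulfonyl)methyl]hepta-2,6-diene | O=S(=O)(c1ccccc1)C[C@@H](C(=C)CO[Si](c2ccccc2)(c2ccccc2)C(C)(C)C)C/C=C(/C)CBr | intermediate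
11 | 1-methylcyclopentene | CC1=CCCC1 | starting material
12 | 5-oxohexanal | CC(=O)CCCC=O | intermediate
13 | ethyl (2E)-2-methyl-7-oxooct-2-enoate | CC(=O)CCC/C=C(\C)C(=O)OCC | intermediate
14 | ethyl (2E)-2-methyl-6-methylidene-7-oxooct-2-enoate | CC(=O)C(=C)CC/C=C(\C)C(=O)OCC | intermediate
15 | ethyl (2E,10Z,13R)-14-{[(tert-butyldiphenylsilyl)oxy]methyl}-2,10-dimethyl-6-methylidene-7-oxo-13-[(phenylsulfonyl)methyl]pentadeca-2,10,14-trienoate | O=S(=O)(c1ccccc1)C[C@@H](C(=C)CO[Si](c2ccccc2)(c2ccccc2)C(C)(C)C)C/C=C(/C)CCC(=O)C(=C)CC/C=C(\C)C(=O)OCC | intermediate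
16 | ethyl (2E,10S,11R,13R)-14-{[(tert-butyldiphenylsilyl)oxy]methyl}-10,11-epoxy-2,10-dimethyl-6-methylidene-7-oxo-13-[(phenylsulfonyl)methyl]pentadeca-2,14-dienoate | O=S(=O)(c1ccccc1)C[C@@H](C(=C)CO[Si](c2ccccc2)(c2ccccc2)C(C)(C)C)C[C@H]3O[C@@]3(C)CCC(=O)C(=C)CC/C=C(\C)C(=O)OCC | intermediate
17 | ethyl (2E,7S,10S,11R,13R)-14-{[(tert-butyldiphenylsilyl)oxy]methyl}-10,11-epoxy-7-hydroxy-2,10-dimethyl-6-methylidene-13-[(phenylsulfonyl)methyl]pentadeca-2,14-dienoate | O=S(=O)(c1ccccc1)C[C@@H](C(=C)CO[Si](c2ccccc2)(c2ccccc2)C(C)(C)C)C[C@H]3O[C@@]3(C)CC[C@H](O)C(=C)CC/C=C(\C)C(=O)OCC | intermediate (not isolated)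
18 | ethyl (2E)-6-[(2S,5R)-5-{(1R,3R)-4-{[(tert-butyldiphenylsilyl)oxy]methyl}-1-hydroxy-3-[(phenylsulfonyl)methyl]pent-4-en-1-yl}-5-methyloxolan-2-yl]-2-methylhepta-2,6-dienoate | O=S(=O)(c1ccccc1)C[C@@H](C(=C)CO[Si](c2ccccc2)(c2ccccc2)C(C)(C)C)C[C@@H](O)[C@@]3(C)CC[C@H](O3)C(=C)CC/C=C(\C)C(=O)OCC | intermediate
19 | ethyl (2E)-6-[(2S,5R)-5-{(1R,3R)-1-[(tert-butyldimethylsilyl)oxy]-4-{[(tert-butyldiphenylsilyl)oxy]methyl}-3-[(phenylsulfonyl)methyl]pent-4-en-1-yl}-5-methyloxolan-2-yl]-2-methylhepta-2,6-dienoate | O=S(=O)(c1ccccc1)C[C@@H](C(=C)CO[Si](c2ccccc2)(c2ccccc2)C(C)(C)C)C[C@@H](O[Si](C)(C)C(C)(C)C)[C@@]3(C)CC[C@H](O3)C(=C)CC/C=C(\C)C(=O)OCC | intermediate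
20 | (2E)-6-[(2S,5R)-5-{(1R,3R)-1-[(tert-butyldimethylsilyl)oxy]-4-{[(tert-butyldiphenylsilyl)oxy]methyl}-3-[(phenylsulfonyl)methyl]pent-4-en-1-yl}-5-methyloxolan-2-yl]-2-methylhepta-2,6-dien-1-ol | O=S(=O)(c1ccccc1)C[C@@H](C(=C)CO[Si](c2ccccc2)(c2ccccc2)C(C)(C)C)C[C@@H](O[Si](C)(C)C(C)(C)C)[C@@]3(C)CC[C@H](O3)C(=C)CC/C=C(\C)CO | intermediate
21 | [(2S,3S)-3-{3-[(2S,5R)-5-{(1R,3R)-1-[(tert-butyldimethylsilyl)oxy]-4-{[(tert-butyldiphenylsilyl)oxy]methyl}-3-[(phenylsulfonyl)methyl]pent-4-en-1-yl}-5-methyloxolan-2-yl]but-3-en-1-yl}-2-methyloxiran-2-yl]methanol | O=S(=O)(c1ccccc1)C[C@@H](C(=C)CO[Si](c2ccccc2)(c2ccccc2)C(C)(C)C)C[C@@H](O[Si](C)(C)C(C)(C)C)[C@@]3(C)CC[C@H](O3)C(=C)CC[C@@H]4O[C@@]4(C)CO | intermediate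
22 | (1S)-4-[(2S,5R)-5-{(1R,3R)-1-[(tert-butyldimethylsilyl)oxy]-4-{[(tert-butyldiphenylsilyl)oxy]methyl}-3-[(phenylsulfonyl)methyl]pent-4-en-1-yl}-5-methyloxolan-2-yl]-1-[(2R)-2-methyloxiran-2-yl]pent-4-en-1-ol, present as its potassium alkoxide | O=S(=O)(c1ccccc1)C[C@@H](C(=C)CO[Si](c2ccccc2)(c2ccccc2)C(C)(C)C)C[C@@H](O[Si](C)(C)C(C)(C)C)[C@@]3(C)CC[C@H](O3)C(=C)CC[C@H](O)[C@@]4(C)CO4 | intermediate (not isolated)
23 | macrocyclic sulfone diol: 14-phenylsulfonyl-3-O-TBS-16-O-TBDPS-4,7-epoxycembra-8(19),15(17)-diene-11,12-diol; C1, C3, C4, C7, C11, C12 as in 28; C14 epimers | C=C(CO[Si](c1ccccc1)(c1ccccc1)C(C)(C)C)[C@@H]1C(S(=O)(=O)c3ccccc3)C[C@@](C)(O)[C@@H](O)CCC(=C)[C@@H]2CC[C@@](C)(O2)[C@H](O[Si](C)(C)C(C)(C)C)C1 | intermediate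
24 | macrocyclic diol: 3-O-TBS-16-O-TBDPS-4,7-epoxycembra-8(19),15(17)-diene-11,12-diol; stereocentres as in 28 | C=C(CO[Si](c1ccccc1)(c1ccccc1)C(C)(C)C)[C@@H]1CC[C@@](C)(O)[C@@H](O)CCC(=C)[C@@H]2CC[C@@](C)(O2)[C@H](O[Si](C)(C)C(C)(C)C)C1 | intermediate
25 | 11-O-acetyl derivative of 24 | C=C(CO[Si](c1ccccc1)(c1ccccc1)C(C)(C)C)[C@@H]1CC[C@@](C)(O)[C@@H](OC(C)=O)CCC(=C)[C@@H]2CC[C@@](C)(O2)[C@H](O[Si](C)(C)C(C)(C)C)C1 | intermediate
26 | 11-O-acetyl-4,7-epoxycembra-8(19),15(17)-diene-3,11,12,16-tetrol; stereocentres as in 28 | C=C(CO)[C@@H]1CC[C@@](C)(O)[C@@H](OC(C)=O)CCC(=C)[C@@H]2CC[C@@](C)(O2)[C@H](O)C1 | intermediate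
27 | the 16-aldehyde (enal) of 26 | C=C(C=O)[C@@H]1CC[C@@](C)(O)[C@@H](OC(C)=O)CCC(=C)[C@@H]2CC[C@@](C)(O2)[C@H](O)C1 | intermediate (not isolated)
28 | target | C=C(C(=O)O)[C@@H]1CC[C@@](C)(O)[C@@H](OC(C)=O)CCC(=C)[C@@H]2CC[C@@](C)(O2)[C@H](O)C1 | target

**Step count and risks**

Total steps: 21. Longest linear sequence: 18 (steps 1–7 and 11–21, from (S)-carvone); steps 8–10 build the second fragment.

Most likely to fail:

1. Step 17 (Proposed new method). What may go wrong: the oxirane migration at the fully substituted C12 may be too slow, so that the carbanion attacks the trisubstituted oxirane directly or the dianion oligomerises. Fallback with known chemistry, from 20: Appel bromination would give the allylic bromide F1. Deprotonation of the sulfone with LiN(iPr)2 under high dilution would close the ring by SN2 alkylation at C13, the classical sulfone-anion macrocyclisation of cembranoids, to the macrocyclic (11E)-alkene F2. Shi epoxidation with the enantiomeric, L-fructose-derived ketone would give the macrocyclic (11S,12S)-oxirane F3. Acid-catalysed hydrolysis (dilute HClO4, THF–H2O), with water attacking the tertiary C12 with inversion, would come back to the route at 23.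

2. Step 11. What may go wrong: before it is alkylated, the enolate may close onto its own enoate by intramolecular conjugate addition or condense with a second ketone molecule. Fallback, from 13: saponification (LiOH) would give the keto acid F4, and the same α-methylenation the methylidene keto acid F5. Its carboxylate–enolate dianion (two equivalents of LiN(iPr)2), in which the carboxylate is no longer a conjugate acceptor, would be alkylated with 10 to the coupled keto acid F6. Ethylation (EtI, K2CO3, DMF) comes back to the route at 15.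

3. Step 12. What may go wrong: poor facial selectivity of the dioxirane on this (Z)-type trisubstituted alkene, or attack of the basic peroxide medium on the methylidene ketone. Fallback, from 9: Sharpless epoxidation of the (Z)-allylic alcohol with L-(+)-diisopropyl tartrate would set the same (3R,4S)-oxirane under directed reagent control and give the epoxy alcohol F7. Conversion into the epoxy triflate F8 (Tf2O, 2,6-lutidine) and alkylation of the lithium enolate of 14 with it comes back to the route at 16, bypassing 10 and 15.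

Further compounds
F1 | step 17 | allylic bromide, the 13-bromo analogue of 20 | O=S(=O)(c1ccccc1)C[C@@H](C(=C)CO[Si](c2ccccc2)(c2ccccc2)C(C)(C)C)C[C@@H](O[Si](C)(C)C(C)(C)C)[C@@]3(C)CC[C@H](O3)C(=C)CC/C=C(\C)CBr
F2 | step 17 | macrocyclic (11E)-alkene, 14-phenylsulfonyl-3-O-TBS-16-O-TBDPS-4,7-epoxycembra-8(19),11,15(17)-triene | C=C(CO[Si](c1ccccc1)(c1ccccc1)C(C)(C)C)[C@@H]1C(S(=O)(=O)c3ccccc3)C/C(C)=C/CCC(=C)[C@@H]2CC[C@@](C)(O2)[C@H](O[Si](C)(C)C(C)(C)C)C1
F3 | step 17 | macrocyclic (11S,12S)-oxirane of F2 | C=C(CO[Si](c1ccccc1)(c1ccccc1)C(C)(C)C)[C@@H]1C(S(=O)(=O)c3ccccc3)C[C@]4(C)O[C@H]4CCC(=C)[C@@H]2CC[C@@](C)(O2)[C@H](O[Si](C)(C)C(C)(C)C)C1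
F4 | step 11 | (2E)-2-methyl-7-oxooct-2-enoic acid | CC(=O)CCC/C=C(\C)C(=O)O
F5 | step 11 | (2E)-2-methyl-6-methylidene-7-oxooct-2-enoic acid | CC(=O)C(=C)CC/C=C(\C)C(=O)O
F6 | step 11 | coupled keto acid, the free acid of 15 | O=S(=O)(c1ccccc1)C[C@@H](C(=C)CO[Si](c2ccccc2)(c2ccccc2)C(C)(C)C)C/C=C(/C)CCC(=O)C(=C)CC/C=C(\C)C(=O)O
F7 | step 12 | [(2S,3R)-3-{(2R)-3-{[(tert-butyldiphenylsilyl)oxy]methyl}-2-[(phenylsulfonyl)methyl]but-3-en-1-yl}-2-methyloxiran-2-yl]methanol | O=S(=O)(c1ccccc1)C[C@@H](C(=C)CO[Si](c2ccccc2)(c2ccccc2)C(C)(C)C)C[C@H]3O[C@@]3(C)CO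
F8 | step 12 | trifluoromethanesulfonate of F7 | O=S(=O)(c1ccccc1)C[C@@H](C(=C)CO[Si](c2ccccc2)(c2ccccc2)C(C)(C)C)C[C@H]3O[C@@]3(C)COS(=O)(=O)C(F)(F)F
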